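**Strategy.** Everything rests on cutting O1–C2 of the pyranone ring (ring C) and reading the anti C2–OAr/C3–OH pair as an opened trans-epoxide. The key step exploits two features: C2 is benzylic to the 4'-oxygenated ring B, whereas C3 lies next to the C4 carbonyl, so an α,β-epoxy ketone can open only at C2; and the phenol oxygen on C8a of ring A is placed to close a six-membered ring. In one operation acid strips three MOM ethers, closes ring C 6-endo, sets C2 by inversion (C3 is carried over from the epoxide) and releases the target. The precursor is an open-chain (2R,3S)-epoxy ketone, made by peptide-catalysed nucleophilic epoxidation of a doubly prenylated chalcone.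

Key step: step 7

Remark: flavanone numbering (O1, C2, C3, C4, C4a, C5–C8, C8a, primed B ring) is used for the target. Poly-L-leucine is assumed to show the same facial sense with chalcone 9 as with simple chalcones, i.e. to give the (2R,3S)-epoxide.

**Step 1**
Reactants: 1 2,4-dihydroxyacetophenone; 2 2-methylbut-3-en-2-ol
Product: 3 1-[2,4-dihydroxy-5-(3-methylbut-2-en-1-yl)phenyl]ethanone
Conditions: BF3·OEt2 (0.3 equiv), dioxane, rt; chromatography
Reagents that add atoms: none
Why: Friedel–Crafts C-prenylation by the dimethylallyl cation should occur mainly at C5 (para to the chelated 2-OH, ortho to the 4-OH) and not at the doubly flanked C3, with the minor 3-prenyl and diprenyl products removed by chromatography.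

**Step 2**
Reactants: 3 1-[2,4-dihydroxy-5-(3-methylbut-2-en-1-yl)phenyl]ethanone
Product: 4 1-[2,4-bis(methoxymethoxy)-5-(3-methylbut-2-en-1-yl)phenyl]ethanone
Conditions: NaH (2.3 equiv), MOMCl (2.4 equiv), DMF, 0 °C to rt
Reagents that add atoms: chloromethyl methyl ether (MOMCl), COCCl
Why: Williamson O-alkylation of both phenoxides, the strong base being needed to break the hydrogen bond of the chelated 2-OH, gives a base-stable ketone for the aldol condensation.

**Step 3**
Reactants: 5 4-hydroxybenzaldehyde; 6 prenyl bromide (1-bromo-3-methylbut-2-ene)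
Product: 7 4-hydroxy-3-(3-methylbut-2-en-1-yl)benzaldehyde
Conditions: KOH, H2O, rt; chromatography
Reagents that add atoms: none
Why: ortho-C-alkylation of the ambident phenoxide, whose oxygen is shielded by hydrogen bonding in water and whose para position is blocked by the formyl group, should give the 3-prenyl phenol, separable from the O-prenyl ether.

**Step 4**
Reactants: 7 4-hydroxy-3-(3-methylbut-2-en-1-yl)benzaldehyde
Product: 8 4-(methoxymethoxy)-3-(3-methylbut-2-en-1-yl)benzaldehyde
Conditions: MOMCl, K2CO3, acetone, rt
Reagents that add atoms: chloromethyl methyl ether (MOMCl), COCCl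
Why: Williamson O-alkylation masks the phenol, whose phenoxide would otherwise deactivate the aldehyde in the condensation.

**Step 5**
Reactants: 4 1-[2,4-bis(methoxymethoxy)-5-(3-methylbut-2-en-1-yl)phenyl]ethanone; 8 4-(methoxymethoxy)-3-(3-methylbut-2-en-1-yl)benzaldehyde
Product: 9 (E)-1-[2,4-bis(methoxymethoxy)-5-(3-methylbut-2-en-1-yl)phenyl]-3-[4-(methoxymethoxy)-3-(3-methylbut-2-en-1-yl)phenyl]prop-2-en-1-one
Conditions: KOH, EtOH–H2O, rt
Reagents that add atoms: none
Why: Claisen–Schmidt condensation of the methyl ketone enolate with the non-enolisable aldehyde, followed by E1cB dehydration, should give the (E)-chalcone; MOM ethers and prenyl groups are stable to base.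

**Step 6**
Reactants: 9 (E)-chalcone
Product: 10 [2,4-bis(methoxymethoxy)-5-(3-methylbut-2-en-1-yl)phenyl]{(2R,3S)-3-[4-(methoxymethoxy)-3-(3-methylbut-2-en-1-yl)phenyl]oxiran-2-yl}methanone
Conditions: poly-L-leucine (cat.), urea–H2O2, DBU, THF, rt
Reagents that add atoms: urea–hydrogen peroxide, NC(N)=O.OO
Why: Juliá–Colonna epoxidation, in which hydroperoxide adds in conjugate fashion to the enone bound at the N-terminus of the helical peptide and the enolate closes on O–O, should give the (2R,3S)-trans-epoxide and leave both nucleophilic prenyl olefins untouched because the oxidant is a nucleophile.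

**Step 7**
Reactants: 10 (2R,3S)-epoxy ketone
Product: 12 lespeflorin B1, (2R,3R)-3,7-dihydroxy-2-[4-hydroxy-3-(3-methylbut-2-en-1-yl)phenyl]-6-(3-methylbut-2-en-1-yl)-2,3-dihydro-4H-chromen-4-one, via free triphenol epoxy ketone 11 (not isolated)
Conditions: HCl (1.25 M in MeOH), MeOH–THF, 0 to 40 °C
Reagents that add atoms: none
Why: Methanolic HCl cleaves the three MOM acetals through oxocarbenium ions that methanol traps as dimethoxymethane, and the freed phenol oxygen of 11 then attacks the protonated oxirane at its benzylic carbon, the only carbon able to carry positive charge thanks to the para-oxygenated B ring, while the carbon next to the carbonyl is deactivated. The closest known reaction type is the acid-mediated cyclisation of 2'-hydroxychalcone epoxides to 2,3-trans-dihydroflavonols, the non-oxidative branch of the Algar–Flynn–Oyamada manifold. Ring C closes by 6-endo-tet opening of the epoxide, favoured over the 5-exo mode (which would lead to a 2-(hydroxybenzyl)benzofuranone) because bond breaking at the benzylic carbon runs ahead of bond making. C2 is set by attack anti to the departing epoxide oxygen, so the (S) benzylic carbon becomes (2R), and C3 keeps the configuration from step 6 because none of its bonds is touched; should the opening drift toward a free benzylic cation, the resident C3 centre should still steer closure to the diequatorial 2,3-trans isomer. The step needs C2-over-C3 regioselectivity, trans selectivity and survival of two prenyl groups beside free phenols: the first two follow from the substitution pattern, the last from dilute acid, mild temperature and short reaction time.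

**Compound list**
1 | 2,4-dihydroxyacetophenone | CC(=O)c1ccc(O)cc1O | starting material
2 | 2-methylbut-3-en-2-ol | C=CC(C)(C)O | starting material
3 | 1-[2,4-dihydroxy-5-(3-methylbut-2-en-1-yl)phenyl]ethanone | CC(=O)c1cc(CC=C(C)C)c(O)cc1O | intermediate
4 | 1-[2,4-bis(methoxymethoxy)-5-(3-methylbut-2-en-1-yl)phenyl]ethanone | CC(=O)c1cc(CC=C(C)C)c(OCOC)cc1OCOC | intermediate
5 | 4-hydroxybenzaldehyde | O=Cc1ccc(O)cc1 | starting material
6 | prenyl bromide (1-bromo-3-methylbut-2-ene) | CC(C)=CCBr | starting material
7 | 4-hydroxy-3-(3-methylbut-2-en-1-yl)benzaldehyde | CC(C)=CCc1cc(C=O)ccc1O | intermediate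
8 | 4-(methoxymethoxy)-3-(3-methylbut-2-en-1-yl)benzaldehyde | COCOc1ccc(C=O)cc1CC=C(C)C | intermediate
9 | (E)-1-[2,4-bis(methoxymethoxy)-5-(3-methylbut-2-en-1-yl)phenyl]-3-[4-(methoxymethoxy)-3-(3-methylbut-2-en-1-yl)phenyl]prop-2-en-1-one | COCOc1cc(OCOC)c(CC=C(C)C)cc1C(=O)/C=C/c1ccc(OCOC)c(CC=C(C)C)c1 | intermediate
10 | [2,4-bis(methoxymethoxy)-5-(3-methylbut-2-en-1-yl)phenyl]{(2R,3S)-3-[4-(methoxymethoxy)-3-(3-methylbut-2-en-1-yl)phenyl]oxiran-2-yl}methanone | COCOc1cc(OCOC)c(CC=C(C)C)cc1C(=O)[C@@H]1O[C@H]1c1ccc(OCOC)c(CC=C(C)C)c1 | intermediate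
11 | [2,4-dihydroxy-5-(3-methylbut-2-en-1-yl)phenyl]{(2R,3S)-3-[4-hydroxy-3-(3-methylbut-2-en-1-yl)phenyl]oxiran-2-yl}methanone | Oc1cc(O)c(CC=C(C)C)cc1C(=O)[C@@H]1O[C@H]1c1ccc(O)c(CC=C(C)C)c1 | intermediate
12 | lespeflorin B1, (2R,3R)-3,7-dihydroxy-2-[4-hydroxy-3-(3-methylbut-2-en-1-yl)phenyl]-6-(3-methylbut-2-en-1-yl)-2,3-dihydro-4H-chromen-4-one | CC(C)=CCc1cc([C@H]2Oc3cc(O)c(CC=C(C)C)cc3C(=O)[C@@H]2O)ccc1O | target

**Total step count:** 7
**Longest linear sequence:** 5 steps (1, 2, 5, 6, 7; the branch 3, 4, 5, 6, 7 is equally long)

**Steps most likely to fail**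

Step 7. Methanol may open the oxirane at the benzylic carbon before the phenol is unmasked, which would erode trans selectivity. Prolonged acid may also cyclise a prenyl group onto its neighbouring phenol. The fallback sets out from 10 and comes back at 12, with a sulfur relay in place of the direct epoxide opening. Benzyl mercaptan with SnCl4 in CH2Cl2 at −20 °C should open the benzylic C–O bond through sulfur and remove the MOM groups at the same time. This would give (2S)-3-(benzylsulfanyl)-1-[2,4-dihydroxy-5-(3-methylbut-2-en-1-yl)phenyl]-2-hydroxy-3-[4-hydroxy-3-(3-methylbut-2-en-1-yl)phenyl]propan-1-one F1, as a mixture of epimers at the sulfur-bearing carbon. Thiophilic activation with AgBF4 in CH2Cl2 at 0 °C should then ionise the C–S bond, and the phenol should close ring C under control of the intact C3 centre to give the trans product 12.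

Step 6. The ortho-alkoxy group on the aroyl ring may reduce binding to the peptide and give poor facial discrimination. The fallback sets out from 9 and comes back at 10, replacing asymmetric catalysis by resolution. Weitz–Scheffer epoxidation (H2O2, NaOH, MeOH–THF, 0 °C) should give the racemic trans-epoxide, that is 10 together with its mirror image, the (2S,3R)-epoxy ketone F2. Preparative HPLC on a chiral stationary phase should then deliver 10.

Step 1. The Friedel–Crafts prenylation may show poor positional selectivity (C3 against C5) and over-alkylation, leaving little of the desired isomer. The fallback sets out from 1 and comes back at 4, fixing the position with a halogen. Bromination with NBS in MeCN at 0 °C should give 1-(5-bromo-2,4-dihydroxyphenyl)ethanone F3. Protection with NaH and MOMCl in DMF should give 1-[5-bromo-2,4-bis(methoxymethoxy)phenyl]ethanone F4. Stille coupling with tributyl(3-methylbut-2-en-1-yl)stannane (Pd(PPh3)4, DMF, 90 °C) should then install the linear prenyl group and give 4.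

**Further compounds**
F1 | step 7 | (2S)-3-(benzylsulfanyl)-1-[2,4-dihydroxy-5-(3-methylbut-2-en-1-yl)phenyl]-2-hydroxy-3-[4-hydroxy-3-(3-methylbut-2-en-1-yl)phenyl]propan-1-one (epimers at C3) | Oc1cc(O)c(CC=C(C)C)cc1C(=O)[C@H](O)C(SCc1ccccc1)c1ccc(O)c(CC=C(C)C)c1
F2 | step 6 | [2,4-bis(methoxymethoxy)-5-(3-methylbut-2-en-1-yl)phenyl]{(2S,3R)-3-[4-(methoxymethoxy)-3-(3-methylbut-2-en-1-yl)phenyl]oxiran-2-yl}methanone (enantiomer of 10) | COCOc1cc(OCOC)c(CC=C(C)C)cc1C(=O)[C@H]1O[C@@H]1c1ccc(OCOC)c(CC=C(C)C)c1
F3 | step 1 | 1-(5-bromo-2,4-dihydroxyphenyl)ethanone | CC(=O)c1cc(Br)c(O)cc1O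
F4 | step 1 | 1-[5-bromo-2,4-bis(methoxymethoxy)phenyl]ethanone | CC(=O)c1cc(Br)c(OCOC)cc1OCOC
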